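**Plan**

1. Retrosynthesis (ring numbering of the target: C1 = C=O, C2 bears CH3, C3, C4 bears OH, C5 bears the chain, C6 = CH2): the C1 ketone is first masked as a dimethyl ketal; then the C4–H bond and the C5–H/C6–H bonds are cut (carbonyl and C=C reduction of a quinone monoketal); then the C1/C4 oxygenation is traced back to a p-methoxyphenol (oxidative dearomatization); last, the C5–C1' bond is cut to 4-methoxy-3-methylphenol and geranylgeranyl bromide.
2. Forward: the all-E C20 chain is joined to the flat arene by ortho C-allylation; PhI(OAc)2/MeOH then turns the arene into the cross-conjugated dienone monoketal. No ring is built: the benzene ring becomes the cyclohexenone ring.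
3. Enabling feature: the six ring carbons carry O at C1 and C4 (para), CH3 at C2 and the chain at C5, which is the pattern of a 2,5-dialkylhydroquinone. With C1 masked as the ketal, C5=C6 is the only α-alkyl/β-H enone bond (next to the free C4 carbonyl); C2=C3 is β,β-disubstituted and the four chain alkenes are isolated.
4. Key step: an ene-reductase reduces C5=C6 only and sets C5 by protonation; a ketoreductase added to the same pot reduces C4=O and sets C4 (cis) before the α-stereocenter can epimerize.
5. Stereochemistry: C5 (S) from the ene-reductase, C4 (S) from the ketoreductase, alkene geometry unchanged from geranylgeraniol. The only protecting group is the ketal that the dearomatization itself installs.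

Key step: step 4

Abbreviation: GG = geranylgeranyl = (2E,6E,10E)-3,7,11,15-tetramethylhexadeca-2,6,10,14-tetraen-1-yl.
Assumption: an ene-reductase and a ketoreductase of the required face selectivity can be picked from commercial enzyme panels, in which both stereopreferences for α-alkyl cyclohexenones and for cyclic enone carbonyls are represented.

**Route**

Step 1
Reactants: 1 (2E,6E,10E)-geranylgeraniol
Product: 2 (2E,6E,10E)-geranylgeranyl bromide
Conditions: PBr3 (0.4 equiv), Et2O, −10 °C, 30 min; used crude
Reagents that add atoms: phosphorus tribromide, BrP(Br)Br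
Why: Bromination of a primary allylic alcohol with PBr3 (SN2 displacement of the intermediate phosphite ester by bromide) at low temperature should give the primary bromide without allylic transposition, so the 2E geometry is kept; no stereocenter is formed.

Step 2
Reactants: 3 4-methoxy-3-methylphenol; 2 geranylgeranyl bromide
Product: 5 2-GG-4-methoxy-5-methylphenol, via sodium 4-methoxy-3-methylphenolate 4 (not isolated)
Conditions: 3 (1.5 equiv), NaH (1.5 equiv), toluene, 0 °C; then 2 (1.0 equiv), 0 °C → rt, dark
Reagents that add atoms: none
Why: Ortho C-allylation of a phenolate: in the non-polar solvent the sodium phenolate reacts as a tight ion aggregate with shielded oxygen, so the primary allylic bromide is attacked in SN2 fashion (E geometry kept) by the ortho carbon, and only the ortho position para to CH3 is unhindered (the other lies between OH and CH3, the para position carries OCH3); excess phenolate limits dialkylation and no stereocenter is formed.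

Step 3
Reactants: 5 2-GG-4-methoxy-5-methylphenol
Product: 6 2-GG-4,4-dimethoxy-5-methylcyclohexa-2,5-dien-1-one
Conditions: PhI(OAc)2 (1.1 equiv), MeOH, 0 °C, 20 min; NaHCO3 (aq) quench
Reagents that add atoms: methanol, CO
Why: Oxidative dearomatization of a p-methoxyphenol with an iodine(III) reagent: ligand exchange at iodine and loss of PhI give a phenoxenium ion stabilized by the para methoxy group, which methanol captures at C4 to give the quinone monoketal; the phenol should be oxidized far faster than the isolated trisubstituted alkenes, and no stereocenter is formed.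

Step 4
Reactants: 6 2-GG-4,4-dimethoxy-5-methylcyclohexa-2,5-dien-1-one
Product: 8 (1S,6S)-6-GG-4,4-dimethoxy-3-methylcyclohex-2-en-1-ol, via (S)-ketone 7 (not isolated)
Conditions: ene-reductase (Old Yellow Enzyme family, (S)-selective), NADP+ (cat.), glucose dehydrogenase, D-glucose (2.5 equiv), KPi buffer pH 7.5, 10% DMSO, 30 °C; then ketoreductase (NADPH-dependent, (1S)-selective), same pot, 30 °C
Reagents that add atoms: none
Why: The flavin-dependent ene-reductase binds 6 through its C1 carbonyl, transfers hydride from FMNH2 to C3 (the β-CH) and a proton from the active-site tyrosine to C2 on the opposite face, and the ketoreductase then delivers the NADPH hydride to the carbonyl of 7; the closest known reaction types are the Old Yellow Enzyme reduction of 2-alkylcyclohex-2-enones and of cross-conjugated cyclohexadienones, and one-pot ene-reductase/alcohol dehydrogenase cascades that give 2-substituted cycloalkanols. No ring is closed; the ring made flat by dearomatization is kept and only its unsaturated positions are filled. C6 of 7 and 8 (C5 of the target) is set by enzyme-controlled protonation of the flavin-bound enolate, and the carbinol center C1 of 8 (C4 of the target) by the face selectivity of the ketoreductase, chosen to give the (1S), cis alcohol. The step needs selectivity for one of six C=C bonds, and the substrate secures it: C2=C3 of 6 is the only α-alkyl, β-H enone bond, the other ring alkene is β,β-disubstituted (CH3 and the quaternary ketal carbon), the four chain alkenes are unactivated, and the ketal keeps 7 from tautomerizing to a hydroquinone. Carbonyl reduction in the same pot removes the acidity of the new α-stereocenter, so it should not racemize. Acceptance of the long lipophilic chain is plausible because enzymes of this family act on fatty-acid-derived cyclic enones, and the cosolvent should help.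

Step 5
Reactants: 8 (1S,6S)-6-GG-4,4-dimethoxy-3-methylcyclohex-2-en-1-ol
Product: 9 (4S,5S)-5-GG-4-hydroxy-2-methylcyclohex-2-en-1-one (target)
Conditions: PPTS (0.1 equiv), acetone–H2O (10:1), 0 °C → rt
Reagents that add atoms: water, O
Why: Acid-catalysed hydrolysis of an allylic dimethyl ketal via the alkene-stabilized oxocarbenium ion is much faster than ionization of the secondary allylic alcohol, so very mild acid should unveil the enone without dehydration to the phenol or protonation of the chain alkenes; both stereocenters are untouched, since neither is α to the new carbonyl.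

**Compound list**

1 | (2E,6E,10E)-geranylgeraniol | CC(C)=CCC/C(C)=C/CC/C(C)=C/CC/C(C)=C/CO | starting material
2 | (2E,6E,10E)-geranylgeranyl bromide | CC(C)=CCC/C(C)=C/CC/C(C)=C/CC/C(C)=C/CBr | intermediate
3 | 4-methoxy-3-methylphenol | COc1ccc(O)cc1C | starting material
4 | sodium 4-methoxy-3-methylphenolate | COc1ccc([O-])cc1C.[Na+] | intermediate
5 | 2-GG-4-methoxy-5-methylphenol | CC(C)=CCC/C(C)=C/CC/C(C)=C/CC/C(C)=C/Cc1cc(OC)c(C)cc1O | intermediate
6 | 2-GG-4,4-dimethoxy-5-methylcyclohexa-2,5-dien-1-one | CC(C)=CCC/C(C)=C/CC/C(C)=C/CC/C(C)=C/CC1=CC(OC)(OC)C(C)=CC1=O | intermediate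
7 | (6S)-6-GG-4,4-dimethoxy-3-methylcyclohex-2-en-1-one | CC(C)=CCC/C(C)=C/CC/C(C)=C/CC/C(C)=C/C[C@H]1CC(OC)(OC)C(C)=CC1=O | intermediate
8 | (1S,6S)-6-GG-4,4-dimethoxy-3-methylcyclohex-2-en-1-ol | CC(C)=CCC/C(C)=C/CC/C(C)=C/CC/C(C)=C/C[C@H]1CC(OC)(OC)C(C)=C[C@H]1O | intermediate
9 | (4S,5S)-5-GG-4-hydroxy-2-methylcyclohex-2-en-1-one | CC(C)=CCC/C(C)=C/CC/C(C)=C/CC/C(C)=C/C[C@H]1CC(=O)C(C)=C[C@H]1O | target

**Step count**

Total step count: 5. Longest linear sequence: 5 steps (1 → 2 → 5 → 6 → 8 → 9).

**Steps most likely to fail**

Step 4. The ene-reductase may bind or turn over the very lipophilic C20-substituted dienone poorly, or the face selectivity of the protonation or of the carbonyl reduction may be insufficient. The fallback sets out from 6 and comes back at 8. Chemoselective copper hydride conjugate reduction of the less substituted enone bond of 6 with [(Ph3P)CuH]6 (toluene, rt) should give the racemic ketone rac-6-GG-4,4-dimethoxy-3-methylcyclohex-2-en-1-one F1. L-Selectride (THF, −78 °C) should reduce this β,β-disubstituted enone in 1,2-fashion from the equatorial direction and give the racemic cis alcohol F2. A lipase-catalysed kinetic resolution (Burkholderia cepacia lipase or Candida antarctica lipase B, vinyl acetate, MTBE, 30 °C) should, by the empirical size rule for secondary alcohols (large group = the branched CH(GG) side), acetylate the (1S,6S) enantiomer to the acetate (1S,6S)-6-GG-4,4-dimethoxy-3-methylcyclohex-2-en-1-yl acetate F3. F3 is separated from the unreacted (1R,6R) alcohol by chromatography, and K2CO3/MeOH returns 8.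

Step 2. O-Alkylation, dialkylation or attack at the hindered ortho carbon may erode the ortho C-allylation. The fallback sets out from 3 and comes back at 5. Bromination of 3 (NBS, MeCN, 0 °C) at the unhindered position ortho to OH should give 2-bromo-4-methoxy-5-methylphenol F4. n-BuLi (2.2 equiv, THF, −78 °C) deprotonates the phenol and exchanges bromine for lithium to give lithium 2-lithio-4-methoxy-5-methylphenolate F5. Its aryl carbon is allylated by 2 in the presence of CuBr·SMe2 (cat.), and aqueous NH4Cl work-up gives 5. The position of the chain is then fixed by the halogen and not by the ambident phenolate.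

Step 5. Ionization of the free allylic alcohol and acid-induced dehydration with aromatization to a phenol may compete with ketal hydrolysis. The fallback sets out from 8 and comes back at 9. Silylation (TBSCl, imidazole, DMF) gives the silyl ether (1S,6S)-1-(tert-butyldimethylsilyloxy)-6-GG-4,4-dimethoxy-3-methylcyclohex-2-ene F6. The ketal is hydrolysed (oxalic acid on wet silica, CH2Cl2) to (4S,5S)-4-(tert-butyldimethylsilyloxy)-5-GG-2-methylcyclohex-2-en-1-one F7, whose oxygen is no longer easily protonated and lost. HF·pyridine (THF/pyridine, 0 °C) then removes the silyl group under buffered conditions to give 9.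

**Further compounds**

F1 | step 4 | rac-6-GG-4,4-dimethoxy-3-methylcyclohex-2-en-1-one | CC(C)=CCC/C(C)=C/CC/C(C)=C/CC/C(C)=C/CC1CC(OC)(OC)C(C)=CC1=O
F2 | step 4 | rac-cis-(1S*,6S*)-6-GG-4,4-dimethoxy-3-methylcyclohex-2-en-1-ol (both enantiomers) | CC(C)=CCC/C(C)=C/CC/C(C)=C/CC/C(C)=C/C[C@H]1CC(OC)(OC)C(C)=C[C@H]1O.CC(C)=CCC/C(C)=C/CC/C(C)=C/CC/C(C)=C/C[C@@H]1CC(OC)(OC)C(C)=C[C@@H]1O
F3 | step 4 | (1S,6S)-6-GG-4,4-dimethoxy-3-methylcyclohex-2-en-1-yl acetate | CC(C)=CCC/C(C)=C/CC/C(C)=C/CC/C(C)=C/C[C@H]1CC(OC)(OC)C(C)=C[C@H]1OC(C)=O
F4 | step 2 | 2-bromo-4-methoxy-5-methylphenol | COc1cc(Br)c(O)cc1C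
F5 | step 2 | lithium 2-lithio-4-methoxy-5-methylphenolate | [Li]Oc1cc(C)c(OC)cc1[Li]
F6 | step 5 | (1S,6S)-1-(tert-butyldimethylsilyloxy)-6-GG-4,4-dimethoxy-3-methylcyclohex-2-ene | CC(C)=CCC/C(C)=C/CC/C(C)=C/CC/C(C)=C/C[C@H]1CC(OC)(OC)C(C)=C[C@H]1O[Si](C)(C)C(C)(C)C
F7 | step 5 | (4S,5S)-4-(tert-butyldimethylsilyloxy)-5-GG-2-methylcyclohex-2-en-1-one | CC(C)=CCC/C(C)=C/CC/C(C)=C/CC/C(C)=C/C[C@H]1CC(=O)C(C)=C[C@H]1O[Si](C)(C)C(C)(C)C
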